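- At 8.0 d your flask, run theta, reads 36.0% target and 63.9% starting material; the target stood at 35.9% one reading earlier, with a scatter of 1 percentage point, so my number for now is that last reading.
- You guessed dead catalyst and I agree: the two readings sum to 99.9%, so the starting material is still there, unconverted, and warmer run beta stalls as well, at 40.8%.

in all of them: starting material 1.4 M; precatalyst 7.3 mM

|  | second substrate | partner | protic impurity | temperature | remark | time |
|---|---|---|---|---|---|---|
| theta | 0.70 M | 1.4 M | 0.42 M | 25 °C | the very flask that is asked about, followed so far |  |
| beta | 0.70 M | 1.4 M | 0.42 M | 31 °C | run made earlier |  |
| flask | 0.700 M | 1.40 M | 0.420 M | 25 °C |  | 8.0 d |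

| run | time / d | target / % | starting material / % |
|---|---|---|---|
| theta | 2.08 | 32.5 | 71.5 |
| theta | 4.00 | 33.6 | 64.4 |
| theta | 6.00 | 35.9 | 64.0 |
| theta | 8.00 | 36.0 | 63.9 |
| beta | 2.08 | 38.0 | 61.5 |
| beta | 4.00 | 41.1 | 60.1 |
| beta | 6.00 | 40.3 | 59.6 |
| beta | 8.00 | 40.8 | 59.0 |

(scatter of a reading: 1 percentage point)

- target that was removed still counts
- the earlier runs were read with a standard deviation of 1 percentage point
- candidate steps: partner + catalyst intermediate B -> spent catalyst; starting material + free catalyst <-> catalyst intermediate A; precatalyst -> free catalyst; second substrate + protic impurity -> quenched substrate; partner + catalyst intermediate A -> free catalyst + target; partner + catalyst intermediate B -> free catalyst + second product; second substrate + free catalyst <-> catalyst intermediate B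
- additions bring no volume worth counting

- north: at 8.0 d raise the temperature by 20 K, then wait 8.0 d
- north-west: change nothing and wait 8.0 d more
- north-east: at 8.0 d take out 90% of the target then present, then wait 8.0 d
- south: at 8.0 d add precatalyst, 100% of the amount charged, then wait 8.0 d

1. target, in percent of the starting material first charged, at 8.0 d
2. the remedy with the largest gain of target, or "none" below 2 percentage points (north / north-west / north-east / south / none)
3. target present, with what was taken out counted in, in percent of the starting material first charged, after north
4. target present, with what was taken out counted in, in percent of the starting material first charged, after south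

- I give north, north-west and north-east no gain over the reading, so I put north at 36.0% again and pick south.
- South needs a rule. Let L be the drop in the natural log of starting material over one catalyst charge, here 0.448.
- Turnover runs through catalyst intermediate A and catalyst death through catalyst intermediate B, both with partner. If both intermediates follow their binding steps, L goes as the inverse of the second substrate concentration.
- Second substrate also meets protic impurity one to one, and that impurity is the limiting reagent of the quench. This gives 0.280 M: the unquenched excess E, second substrate charged minus protic impurity charged.
- Now take both ends. The first charge starts at 0.700 M and, once the quench has finished, stands at E or below, as the catalyst steps take some too. The straight average of the two ends is 0.490 M.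
- A second charge works at E or below, so on this rule I estimate its L at 0.784 and your flask after south at 70.8% target, and I take both as estimates on the low side.
- The forecast gives 36% now, south as best, 36.6% after north and 58% after south, lower than my figure, on its ground that “Per charge, starting material falls by a roughly constant factor”.
- Your flask gives 36.3%, with south best at a gain of 41 points, 36.5% after north and 77.7% after south, above my estimate.

    partner + catalyst intermediate B → spent catalyst (k = 0.880 /M/h, Ea = 67.0 kJ/mol)
    starting material + free catalyst ⇌ catalyst intermediate A (K = 5.20 /M, k = 24.0 /M/h, Ea = 71.0 kJ/mol, ΔH = −37.0 kJ/mol)
    precatalyst → free catalyst (k = 1.20 /h, Ea = 86.0 kJ/mol)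
    second substrate + protic impurity → quenched substrate (k = 0.220 /M/h, Ea = 86.0 kJ/mol)
    partner + catalyst intermediate A → free catalyst + target (k = 5.70 /M/h, Ea = 69.0 kJ/mol)
    partner + catalyst intermediate B → free catalyst + second product (k = 16.0 /M/h, Ea = 55.0 kJ/mol)
    second substrate + free catalyst ⇌ catalyst intermediate B (K = 3.40 /M, k = 17.0 /M/h, Ea = 52.0 kJ/mol, ΔH = −85.0 kJ/mol)
    (constants at 25 °C)

- At 8.00 d your flask holds 0.140 M of second substrate, below E, with 0.048% of the protic impurity left. In the neighbouring flask, charged with 0.17 M of second substrate, E comes to −0.250 M: the sign says the protic impurity charged exceeds the second substrate charged, so the reckoning gives no unquenched excess. That flask ends with 0% of its second substrate, 69% of its protic impurity, 27.1% of the catalyst as spent catalyst, and 92.7% target.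

All runs were generated by integration with made-up constants, and the scatter is random.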